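# Proposed synthesis of CNP0113462.3 by an amine-catalysed double Michael annulation

## Analysis of the target

The target is an elemanolide: one cyclohexane (C5–C10, elemane numbering, β = face of the C10 methyl C14) in which every ring carbon is substituted. A trans-fused α-methylene-γ-lactone (C11–C13) spans C7–C8 and is closed on O8. C5 bears a 2-propenal arm (C4 with C3 and C15, β), C6 an angelate (β), C9 a free hydroxyl (α), and C10 the methyl together with a monosubstituted oxirane (C1–C2, α, C1 of R configuration). In the chair the arms at C5 and C7 and the lactone oxygen at C8 are equatorial, whereas the C6 ester, the C9 hydroxyl and the C10 methyl are axial. The C6 oxygen is therefore syn-axial to the methyl, and O8 and O9 are cis. The stereochemical problem is six contiguous ring stereocentres, one of them the quaternary C10 flanked by two tertiary carbons, plus the exocyclic C1. The sensitive groups are three electrophilic alkenes (methylene lactone, acrolein, and the angelate, which isomerises easily from Z to E), the epoxide, and a lactone carbonyl that could close on O6 in place of O8; together they dictate a narrow order of late steps. The strategy rests on the position of the C6 oxygen between C5 and C7. If C6 carries a nitro group, C5=C6 is a nitroalkene, C7 is the β-carbon of an enoate, and C10 (with C1) is the α-carbon of an aldehyde. Two conjugate additions then close the ring, and the cis C8/C9 diol maps onto an erythrose-derived lactone.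

## Retrosynthetic reasoning

**C15 oxidation level.** The 2-substituted acrolein is the most fragile group, so it is made last: 31 comes from allylic diol 30 by an oxidation that touches only the allylic alcohol. Diol 30 comes from bis-silyl ether 29, whose two silyl groups (O9, O15) fall together.

**Angelate.** The C6–O acyl bond is cut to give alcohol 27 and angelic acid 28. The ester is put on after the methylene lactone, because the enolate chemistry that makes the methylene group would deprotonate or isomerise an angelate. O9 stays silylated at this point, so the two axial hydroxyls are never free together and no selectivity between them is asked for.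

**α-Methylene group.** C11=C13 is cut back to the saturated lactone 23 (Mannich reaction, then elimination). The C6 hydroxyl is masked for this step as a trimethylsilyl ether, because a free C6 alkoxide next to the lactone could translactonise to O6.

**C6 alcohol.** The axial C6–O bond of 22 comes from ketone 21 by hydride delivery from the equatorial side; the syn-axial C10 methyl blocks the other trajectory.

**Epoxide.** C1–C2 is cut to aldehyde 20 and a one-carbon sulfonium ylide. This placement is forced from three sides:
- A hydride step before it would reduce the aldehyde, so the epoxide must precede the C6 reduction.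
- The acid needed to open the acetonide would endanger an epoxide, so the epoxide must follow that step.
- O9 must be silylated (20 from 19), because a free β-alkoxide next to the aldehyde would cleave C9–C10 by retro-aldol reaction under the basic ylide.

**Lactone and acetonide.** The C12–O8 bond and the acetonide lead back to keto ester 17. Lactonisation is done while C6 is still a ketone. Then only O8 can reach the ester, and the regiochemistry of the lactone (8,12 and not 6,12) is settled before a C6 hydroxyl exists.

**C6 ketone.** Ketone 17 comes from nitro compound 15 by a Nef reaction. At this stage C5 and C7 are both α to the carbonyl and the ring still carries the cis-fused acetonide, so both centres can be equilibrated to the arrangement with both arms equatorial. This is why the annulation needs kinetic control only at C10.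

**Key disconnection.** C5–C10 and C6–C7 of 15 are cut together. The C6 nitronate is the product of the first conjugate addition and the nucleophile of the second, so aldehyde 6 and nitrodiene 13 give the fully substituted ring, with all four carbon arms, in one operation. Cutting here and not elsewhere puts the two hetero-substituted carbons C8 and C9 into a chiral-pool fragment and leaves no ring stereocentre to a separate asymmetric step.

**Aldehyde 6.** The C7=C11 bond is cut by Wittig disconnection (5 from alcohol 3 through aldehyde 4). The C10–C1 unit goes back to the lactone carbonyl of 1 through methyl addition (lactol 2) and methoxymethylene homologation (3). The enol ether is unmasked last, because the α-branched, β-alkoxy aldehyde is the least stable member of the series.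

**Nitrodiene 13.** The C5=C6 bond is cut by Henry disconnection to enal 9 and nitromethane 10 (through 11 and 12). Enal 9 comes from diol 7 by monosilylation (8) and allylic oxidation.

## Alternatives that were turned down

**Alternative 1: enone–cyclobutene photocycloaddition, then thermal opening.** The cut is at C4–C5 and C1–C10: both arms come from one cyclobutene. Irradiation of enone A2 with cyclobutene ester A3 would give the tricyclic adduct A1, and heating would open its bicyclo[2.2.0]hexane unit to the C10 vinyl group and the C5 acrylate arm.
- For: the quaternary C10 and both unsaturated arms arise in two steps, C15 arrives as an ester at nearly the right oxidation level, and a photochemical bond formation is little troubled by steric congestion. On this point it is stronger than the chosen route, whose key step must form the most hindered bond of the molecule by a polar addition.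
- Against: in A1 the carbons C7 and C8 are bare methylenes. The acetate arm can be alkylated onto C7 next to the ketone, but the C8 oxygen has to be introduced at an unactivated position, and the trans lactone, the C6 alcohol and the C9 configuration all need separate later control. The trans relation of the two arms would depend on a thermal Cope equilibrium. The epoxide would have to come from the vinyl group, the least nucleophilic of the alkenes then present.
- Comparison: the chosen strategy gives in exchange a ring that leaves the annulation with all six substituents and their heteroatoms in place, and an epoxide made from an aldehyde with no competing alkene.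

**Alternative 2: Barbier allylation–lactonisation cascade.** The cut is at C7–C8 and at the lactone C–O bond. A low-valent metal (divalent chromium or zinc) would turn an acyclic bromomethyl enoate into an allylmetal that adds through C7 to a C8 aldehyde, and the C8 alkoxide would acylate to give A4.
- For: carbocycle, C7, C8 and the finished α-methylene lactone come in one step, and the lactone cannot close on O6 because that oxygen is an ether. On the end-game this is clearly stronger than the chosen route, which needs a separate methylenation and a silyl detour around it.
- Against: the acyclic precursor must already hold C5, C6, C9 and the quaternary C10 as a contiguous array, each set by its own step, together with a geometrically defined bromomethyl enoate. The two new centres depend on a crowded chair transition state. A4 still needs its C10 vinyl group epoxidised selectively in the presence of the 1,1-disubstituted alkene and the methylene lactone.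
- Comparison: the chosen strategy is longer after the ring is formed, but it reaches the ring from two short fragments and meets the epoxide problem at the aldehyde stage.

**Alternative 3: oxyallyl–fulvene (4+3) cycloaddition, then bridge cleavage.** The cut is at C7–C8 and C5–C10. An alkoxy oxyallyl cation (C8–C9–C10) would add across the ring diene of fulvene A6 to give the bicyclic ketone A5, whose six-membered ring is C5–C10; cleaving the etheno bridge would free C4 and C11 as cis carbonyl arms.
- For: one cycloaddition fixes C5, C7, C8 and C10 on a rigid bicycle, the cis relation of the two arms is automatic, and C8 and C9 arrive oxygenated. In stereochemical reliability of the ring-forming step it is at least as strong as the chosen route.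
- Against: the periselectivity of a fulvene is uncertain. C10 arrives tertiary and must be quaternised next to a bridgehead. The two aldehydes from bridge cleavage are nearly equivalent and must be told apart, then C4 has to gain C3 and C15 and C11 has to gain C12 and C13. The isopropylidene must be cleaved to give the C6 carbonyl without loss of control over the other alkene.
- Comparison: the step count after the key step would be well above that of the chosen route, in which the arms enter with their full carbon count, apart from C2 and C13.

Key step: step 9

## Conventions and assumptions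

- Abbreviations: TBDPS = tert-butyldiphenylsilyl, TES = triethylsilyl, TMS = trimethylsilyl.
- Assumption on the catalyst: the route is written for the enantiomer matched with the C9 stereocentre; this enantiomer is chosen by trial.
- Assumption on 14 and 15: they are drawn with the C5 and C7 configuration of the target; if the annulation delivers epimers at these two centres, they are carried on as such and converge at 17 in step 10.

## Route

Step 1
Reactants: 1 2,3-O-isopropylidene-D-erythronolactone
Product: 2 methyl lactol (1-deoxy-3,4-O-isopropylidene-D-erythro-pent-2-ulofuranose; anomeric mixture)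
Conditions: MeLi (1.1 equiv), THF, −78 °C; then H2O
Reagents that add atoms: methyllithium, [Li]C
Why: 1,2-Addition of one equivalent of MeLi to the lactone carbonyl stops at the tetrahedral lithium alkoxide at −78 °C and gives the lactol on quench; both dioxolane stereocentres are untouched.

Step 2
Reactants: 2 methyl lactol
Product: 3 enol ether alcohol [cis-4-(hydroxymethyl)-5-(1-methoxyprop-1-en-2-yl)-2,2-dimethyl-1,3-dioxolane; E/Z mixture]
Conditions: Ph3P(CH2OMe)Cl (3.5 equiv), KOt-Bu (3.4 equiv), THF, 0 °C → rt
Reagents that add atoms: (methoxymethylene)triphenylphosphorane, COC=P(c1ccccc1)(c1ccccc1)c1ccccc1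
Why: Under the basic ylide the lactol opens to the hydroxy ketone alkoxide, which undergoes Wittig methoxymethylenation; the excess of ylide covers the acidic hydroxyl. The enol ether geometry is irrelevant because C10 is planarised again later.

Step 3
Reactants: 3 enol ether alcohol
Product: 5 (E)-enoate enol ether, via aldehyde 4 (not isolated)
Conditions: Dess–Martin periodinane, pyridine, CH2Cl2, 0 °C → rt; then Ph3P=CHCO2Me, rt
Reagents that add atoms: methyl (triphenylphosphoranylidene)acetate, COC(=O)C=P(c1ccccc1)(c1ccccc1)c1ccccc1
Why: Buffered Dess–Martin oxidation spares the acid-sensitive enol ether, and the configurationally labile α-alkoxy aldehyde is trapped at once by the stabilised ylide (tandem oxidation–Wittig), which should give mainly the (E)-enoate.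

Step 4
Reactants: 5 (E)-enoate enol ether
Product: 6 acetonide of methyl (E)-4,5-dihydroxy-6-methyl-7-oxohept-2-enoate (erythro diol; both C10 epimers)
Conditions: TsOH·H2O (0.1 equiv), acetone/H2O (10:1), rt
Reagents that add atoms: water, O
Why: Acid-catalysed enol ether hydrolysis (C-protonation at C10, collapse of the hemiacetal); acetone as solvent keeps the acetonide in place by mass action. The C10 mixture is harmless because the next reaction of 6 passes through the enamine.

Step 5
Reactants: 7 2-methylenepropane-1,3-diol
Product: 8 2-[(tert-butyldiphenylsilyloxy)methyl]prop-2-en-1-ol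
Conditions: NaH (1.0 equiv), THF, 0 °C; then TBDPSCl (1.0 equiv), rt
Reagents that add atoms: tert-butyl(chloro)diphenylsilane, CC(C)(C)[Si](Cl)(c1ccccc1)c1ccccc1
Why: Monosilylation of a symmetrical diol through its sparingly soluble mono-sodium alkoxide, which is silylated once.

Step 6
Reactants: 8 mono-TBDPS ether
Product: 9 2-[(tert-butyldiphenylsilyloxy)methyl]prop-2-enal
Conditions: MnO2 (activated, excess), CH2Cl2, rt
Reagents that add atoms: none
Why: MnO2 oxidises allylic alcohols to enals under neutral conditions and leaves the silyl ether alone.

Step 7
Reactants: 9 enal; 10 nitromethane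
Product: 11 racemic nitro aldol [3-(TBDPS-oxymethyl)-1-nitrobut-3-en-2-ol]
Conditions: MeNO2 (10 equiv), KOt-Bu (0.1 equiv), THF/t-BuOH (1:1), 0 °C, short time; AcOH quench
Reagents that add atoms: none
Why: Base-catalysed Henry addition; low temperature, excess nitromethane and a short reaction time favour the fast 1,2-addition over conjugate addition to the α-substituted enal. The carbinol centre is removed in the next step.

Step 8
Reactants: 11 nitro aldol
Product: 13 (E)-3-[(tert-butyldiphenylsilyloxy)methyl]-1-nitrobuta-1,3-diene, via mesylate 12 (not isolated)
Conditions: MsCl, Et3N, CH2Cl2, −40 → 0 °C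
Reagents that add atoms: none
Why: Mesylation and E1cB elimination of the nitro aldol give the thermodynamically preferred (E)-nitroalkene; the diene is used without storage.

Step 9
Reactants: 6 aldehyde enoate; 13 nitrodiene
Product: 15 nitrocyclohexane carbaldehyde (C10 β-Me/α-CHO; O8 and O9 α as acetonide; C7 β-CH2CO2Me; C6 α-NO2; C5 β-arm), via acyclic Michael adduct 14 (not isolated)
Conditions: 1-(trans-2-aminocyclohexyl)-3-[3,5-bis(trifluoromethyl)phenyl]thiourea (20 mol %, the enantiomer that gives 10S), PhCO2H (20 mol %), H2O (2 equiv), toluene, rt; then DBU (0.3 equiv), 0 °C → rt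
Reagents that add atoms: none
Why: The primary amine condenses with 6 to the (E)-enamine, which erases the C10 mixture, while the thiourea binds the nitro group of 13. C10 attacks C5, the carbon β to nitro, and hydrolysis of the iminium releases 14; DBU then forms the C6 nitronate, which adds to C7 of the enoate and closes the cyclohexane by a 6-exo-trig Michael addition. The closest known reactions are the primary-amine–thiourea-catalysed addition of α,α-disubstituted aldehydes to nitroalkenes and the amine-catalysed Michael–Michael annulation of 7-oxohept-2-enoates with nitroalkenes. C10 is set by the catalyst, which shields one enamine face, in the pairing matched with the adjacent C9 stereocentre. C7 follows from a chair transition state with the enoate equatorial on a chain whose C8–C9 bond is held gauche by the dioxolane, and C6 from DBU equilibration to the equatorial nitro group. C5 depends on the relative topicity of the first addition and is not relied upon, because it is corrected in step 10. The step needs 1,4- and not 1,6-addition to the diene, which the hydrogen-bonded nitro group favours by holding C5 next to the enamine carbon. It also needs attack on the nitroalkene and not on the enoate; the much higher electrophilicity of the nitroalkene secures this, and intramolecular enamine addition to the enoate would form a four-membered ring.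

Step 10
Reactants: 15 nitrocyclohexane carbaldehyde
Product: 17 C6 keto aldehyde (acetonide; both arms equatorial), via sodium nitronate 16 (not isolated)
Conditions: NaOMe (1.05 equiv), MeOH, 0 °C; then aq. TiCl3, NH4OAc (pH 5–6), THF/H2O, 0 °C → rt; then DBU (0.2 equiv), CH2Cl2, rt, short time
Reagents that add atoms: water, O
Why: The nitronate is reduced by aqueous TiCl3 to the imine, which hydrolyses to the ketone (reductive Nef reaction); aldehyde, ester, acetonide and silyl ether tolerate the buffered medium. DBU then equilibrates C5 and C7, both α to the ketone, to the isomer with both arms equatorial (only the C10 methyl and O9 axial), so whatever the annulation gave at these centres converges here.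

Step 11
Reactants: 17 keto aldehyde
Product: 19 keto aldehyde 8,12-lactone with free C9 hydroxyl, via dihydroxy ester 18 (not isolated)
Conditions: AcOH/H2O (4:1), 45 °C; then PPTS (cat.), toluene, 60 °C
Reagents that add atoms: none
Why: Acid hydrolysis of the acetonide, then acid-catalysed lactonisation; only O8 can reach the ester, and with C6 a ketone no 6,12-lactone can form, so the trans-fused 8,12-lactone results. The TBDPS ether survives these conditions.

Step 12
Reactants: 19 hydroxy lactone
Product: 20 C9 TES ether
Conditions: TESOTf (1.2 equiv), 2,6-lutidine, CH2Cl2, −78 °C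
Reagents that add atoms: triethylsilyl trifluoromethanesulfonate, CC[Si](CC)(CC)OS(=O)(=O)C(F)(F)F
Why: Silylation of the axial C9 hydroxyl blocks retro-aldol cleavage of the β-hydroxy aldehyde under the basic conditions of the next step and keeps O9 distinct from O6 to the end.

Step 13
Reactants: 20 keto aldehyde
Product: 21 (1R)-epoxide (oxiranyl on C10; C6 ketone unchanged)
Conditions: Me3S+ I− (1.3 equiv), KN(SiMe3)2 (1.2 equiv), THF, −20 → 0 °C
Reagents that add atoms: dimethylsulfonium methylide (from trimethylsulfonium iodide), [CH2-][S+](C)C
Why: Corey–Chaykovsky methylene transfer: the ylide adds to the aldehyde, which is far more reactive than a ketone flanked by two tertiary carbons, and the betaine closes to the oxirane. C1 should form with R configuration if the formyl group reacts in the rotamer with its hydrogen under the ring and its oxygen turned away from the axial C9–O bond, the ylide approaching anti to C5 past the equatorial H9. This is the least secure stereocentre of the route.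

Step 14
Reactants: 21 keto epoxide
Product: 22 6β (axial) alcohol
Conditions: LiBH(s-Bu)3 (1.2 equiv), THF, −78 °C; AcOH quench at −78 °C
Reagents that add atoms: none
Why: The bulky borohydride attacks C6 from the equatorial (α) side because the axial trajectory is blocked by the syn-axial C10 methyl, which gives the axial alcohol. At −78 °C lactone and epoxide are not reduced, and the cold acidic quench keeps the alkoxide from attacking the lactone.

Step 15
Reactants: 22 alcohol
Product: 23 C6 TMS ether
Conditions: Me3SiCl, imidazole, DMF, 0 °C → rt
Reagents that add atoms: chlorotrimethylsilane, C[Si](C)(C)Cl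
Why: Silylation masks the C6 hydroxyl so that the enolate chemistry of the next step cannot start a translactonisation to O6; the small silyl group goes onto the hindered axial alcohol and is removed later by very mild acid.

Step 16
Reactants: 23 lactone
Product: 27 α-methylene lactone with free C6 hydroxyl, via Mannich base 24 (not isolated), via methiodide 25 (not isolated), via TMS ether 26 (not isolated)
Conditions: LiN(i-Pr)2 (1.5 equiv), THF, −78 °C; CH2=NMe2+ I−, −78 → 0 °C; MeI, MeOH, rt; aq. NaHCO3, CH2Cl2; then citric acid, MeOH, 0 °C
Reagents that add atoms: N,N-dimethylmethyleneiminium iodide, C=[N+](C)C.[I-]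
Why: Kinetic lactone enolate formation and Mannich reaction give 24; exhaustive methylation and mild base eliminate trimethylamine to the α-methylene lactone, and citric acid in methanol cleaves only the TMS ether. Epoxide, TES ether and TBDPS ether are inert to these conditions.

Step 17
Reactants: 27 alcohol; 28 angelic acid [(Z)-2-methylbut-2-enoic acid]
Product: 29 6-O-angelate
Conditions: 28, 2,4,6-trichlorobenzoyl chloride, Et3N, toluene, rt; then 27, 75 °C
Reagents that add atoms: none
Why: Yamaguchi-type esterification: the C6 hydroxyl, the only free hydroxyl, attacks the mixed anhydride at the unhindered angeloyl carbonyl. Working without DMAP in toluene limits Z to E isomerisation to the tiglate.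

Step 18
Reactants: 29 bis-silyl ether
Product: 30 diol (free C9 and C15 hydroxyls)
Conditions: HF·pyridine, pyridine, THF, 0 °C → rt
Reagents that add atoms: none
Why: Buffered fluoride cleaves both silyl ethers through Si–F bond formation and should leave the epoxide, the esters and the methylene lactone untouched.

Step 19
Reactants: 30 diol
Product: 31 CNP0113462.3
Conditions: MnO2 (activated, excess), CH2Cl2, rt
Reagents that add atoms: none
Why: MnO2 oxidises only the allylic primary alcohol to the 2-substituted acrolein; the secondary C9 hydroxyl is not allylic and stays.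

## Compound list

1 | 2,3-O-isopropylidene-D-erythronolactone, (3aR,6aR) | C1[C@H]2OC(C)(C)O[C@H]2C(=O)O1 | starting material
2 | methyl lactol of 1 (1-deoxy-3,4-O-isopropylidene-D-erythro-pent-2-ulofuranose, anomeric mixture) | C1[C@H]2OC(C)(C)O[C@H]2C(C)(O)O1 | intermediate
3 | cis-dioxolane with CH2OH (C7) and 1-methoxyprop-1-en-2-yl (C10, C1) groups, E/Z mixture | OC[C@H]1OC(C)(C)O[C@H]1C(C)=COC | intermediate
4 | C7 aldehyde of 3 | O=C[C@H]1OC(C)(C)O[C@H]1C(C)=COC | intermediate (not isolated)
5 | methyl (E)-enoate with enol ether (C12–C11=C7–C8–C9–C10=C1–OMe) | COC(=O)/C=C/[C@H]1OC(C)(C)O[C@H]1C(C)=COC | intermediate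
6 | acetonide of methyl (E)-4,5-dihydroxy-6-methyl-7-oxohept-2-enoate, erythro diol, C10 epimers | COC(=O)/C=C/[C@H]1OC(C)(C)O[C@H]1C(C)C=O | intermediate (precursor of the key step)
7 | 2-methylenepropane-1,3-diol | C=C(CO)CO | starting material
8 | 2-[(tert-butyldiphenylsilyloxy)methyl]prop-2-en-1-ol | C=C(CO)CO[Si](c1ccccc1)(c1ccccc1)C(C)(C)C | intermediate
9 | 2-[(tert-butyldiphenylsilyloxy)methyl]prop-2-enal | C=C(C=O)CO[Si](c1ccccc1)(c1ccccc1)C(C)(C)C | intermediate
10 | nitromethane | C[N+](=O)[O-] | starting material
11 | 3-[(tert-butyldiphenylsilyloxy)methyl]-1-nitrobut-3-en-2-ol, racemic | [O-][N+](=O)CC(O)C(=C)CO[Si](c1ccccc1)(c1ccccc1)C(C)(C)C | intermediate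
12 | mesylate of 11 | [O-][N+](=O)CC(OS(C)(=O)=O)C(=C)CO[Si](c1ccccc1)(c1ccccc1)C(C)(C)C | intermediate (not isolated)
13 | (E)-3-[(tert-butyldiphenylsilyloxy)methyl]-1-nitrobuta-1,3-diene | [O-][N+](=O)/C=C/C(=C)CO[Si](c1ccccc1)(c1ccccc1)C(C)(C)C | intermediate (precursor of the key step)
14 | acyclic γ-nitro aldehyde (C5–C10 bond formed; enoate intact) | COC(=O)/C=C/[C@H]1OC(C)(C)O[C@H]1[C@@](C)(C=O)[C@@H](C[N+](=O)[O-])C(=C)CO[Si](c1ccccc1)(c1ccccc1)C(C)(C)C | intermediate (not isolated)
15 | nitrocyclohexane carbaldehyde: C10 β-Me/α-CHO, O8/O9 α (acetonide), C7 β-CH2CO2Me, C6 α-NO2, C5 β-[3-(TBDPS-oxy)prop-1-en-2-yl] | CC1(C)O[C@@H]2[C@@H](CC(=O)OC)[C@H]([N+](=O)[O-])[C@@H](C(=C)CO[Si](c3ccccc3)(c3ccccc3)C(C)(C)C)[C@](C)(C=O)[C@@H]2O1 | intermediate (product of the key step)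
16 | sodium nitronate of 15 | CC1(C)O[C@@H]2[C@@H](CC(=O)OC)C(=[N+]([O-])[O-])[C@@H](C(=C)CO[Si](c3ccccc3)(c3ccccc3)C(C)(C)C)[C@](C)(C=O)[C@@H]2O1.[Na+] | intermediate (not isolated)
17 | C6 keto aldehyde, acetonide, C5 and C7 arms β (equatorial) | CC1(C)O[C@@H]2[C@@H](CC(=O)OC)C(=O)[C@@H](C(=C)CO[Si](c3ccccc3)(c3ccccc3)C(C)(C)C)[C@](C)(C=O)[C@@H]2O1 | intermediate
18 | 8α,9α-dihydroxy keto aldehyde methyl ester | O[C@@H]1[C@@H](CC(=O)OC)C(=O)[C@@H](C(=C)CO[Si](c2ccccc2)(c2ccccc2)C(C)(C)C)[C@](C)(C=O)[C@@H]1O | intermediate (not isolated)
19 | trans-fused 8,12-lactone, C6 ketone, C10 α-CHO, 9α-OH | O=C1O[C@@H]2[C@@H](C1)C(=O)[C@@H](C(=C)CO[Si](c3ccccc3)(c3ccccc3)C(C)(C)C)[C@](C)(C=O)[C@@H]2O | intermediate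
20 | 9α-O-TES ether of 19 | O=C1O[C@@H]2[C@@H](C1)C(=O)[C@@H](C(=C)CO[Si](c3ccccc3)(c3ccccc3)C(C)(C)C)[C@](C)(C=O)[C@@H]2O[Si](CC)(CC)CC | intermediate
21 | (1R)-1,2-epoxide on C10 (α), C6 ketone, 8,12-lactone | O=C1O[C@@H]2[C@@H](C1)C(=O)[C@@H](C(=C)CO[Si](c3ccccc3)(c3ccccc3)C(C)(C)C)[C@](C)([C@@H]3CO3)[C@@H]2O[Si](CC)(CC)CC | intermediate
22 | 6β-alcohol (axial) | O=C1O[C@@H]2[C@@H](C1)[C@@H](O)[C@@H](C(=C)CO[Si](c3ccccc3)(c3ccccc3)C(C)(C)C)[C@](C)([C@@H]3CO3)[C@@H]2O[Si](CC)(CC)CC | intermediate
23 | 6β-O-TMS ether of 22 | O=C1O[C@@H]2[C@@H](C1)[C@@H](O[Si](C)(C)C)[C@@H](C(=C)CO[Si](c3ccccc3)(c3ccccc3)C(C)(C)C)[C@](C)([C@@H]3CO3)[C@@H]2O[Si](CC)(CC)CC | intermediate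
24 | 11-(dimethylaminomethyl) lactone (C11 epimers) | CN(C)CC1C(=O)O[C@@H]2[C@@H]1[C@@H](O[Si](C)(C)C)[C@@H](C(=C)CO[Si](c3ccccc3)(c3ccccc3)C(C)(C)C)[C@](C)([C@@H]3CO3)[C@@H]2O[Si](CC)(CC)CC | intermediate (not isolated)
25 | trimethylammonium iodide of 24 | C[N+](C)(C)CC1C(=O)O[C@@H]2[C@@H]1[C@@H](O[Si](C)(C)C)[C@@H](C(=C)CO[Si](c3ccccc3)(c3ccccc3)C(C)(C)C)[C@](C)([C@@H]3CO3)[C@@H]2O[Si](CC)(CC)CC.[I-] | intermediate (not isolated)
26 | α-methylene lactone, 6β-O-TMS | C=C1C(=O)O[C@@H]2[C@@H]1[C@@H](O[Si](C)(C)C)[C@@H](C(=C)CO[Si](c3ccccc3)(c3ccccc3)C(C)(C)C)[C@](C)([C@@H]3CO3)[C@@H]2O[Si](CC)(CC)CC | intermediate (not isolated)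
27 | α-methylene lactone, 6β-OH, 9α-OTES, 15-OTBDPS | C=C1C(=O)O[C@@H]2[C@@H]1[C@@H](O)[C@@H](C(=C)CO[Si](c3ccccc3)(c3ccccc3)C(C)(C)C)[C@](C)([C@@H]3CO3)[C@@H]2O[Si](CC)(CC)CC | intermediate
28 | angelic acid, (Z)-2-methylbut-2-enoic acid | C/C=C(/C)C(=O)O | starting material
29 | 6β-O-angelate, 9α-OTES, 15-OTBDPS | C=C1C(=O)O[C@@H]2[C@@H]1[C@@H](OC(=O)/C(C)=C\C)[C@@H](C(=C)CO[Si](c3ccccc3)(c3ccccc3)C(C)(C)C)[C@](C)([C@@H]3CO3)[C@@H]2O[Si](CC)(CC)CC | intermediate
30 | 6β-O-angelate, 9α-OH, 15-OH | C=C1C(=O)O[C@@H]2[C@@H]1[C@@H](OC(=O)/C(C)=C\C)[C@@H](C(=C)CO)[C@](C)([C@@H]3CO3)[C@@H]2O | intermediate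
31 | CNP0113462.3 | C=C1C(=O)O[C@@H]2[C@@H]1[C@@H](OC(=O)/C(C)=C\C)[C@@H](C(=C)C=O)[C@](C)([C@@H]1CO1)[C@@H]2O | target

## Step count and least certain steps

Total step count: 19. Longest linear sequence: 15 steps (steps 1–4 or steps 5–8, then steps 9–19).

**Step 9 (key step).** The enamine of an aldehyde branched at both its α- and β-carbons may form and react slowly, and the new C5–C10 bond joins a quaternary to a tertiary carbon. Addition may go 1,6 to the unsubstituted diene terminus C3. The primary amine may be consumed by aza-Michael addition to the nitrodiene. Facial selectivity at C10 may be poor if catalyst and C9 stereocentre are mismatched in both pairings. The fallback sets out from 6 and replaces enamine catalysis by a preformed enol silane. Aldehyde 6 is converted into its trimethylsilyl enol ether F1 (Me3SiCl, Et3N, NaI, MeCN). F1 is combined with 13 under TiCl2(Oi-Pr)2 at −78 °C in a Mukaiyama–Michael addition, in which the nitroalkene reacts as a heterodiene and bond formation is tied to C5. Work-up with KF in methanol gives 14, now isolated, and DBU closes the ring to 15, where the route is rejoined. C10 then depends on substrate control alone, and epimers would be separated at 15.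

**Step 13.** Facial selectivity at C1 may be poor or reversed, because two rotamers of the formyl group compete. The ylide may also be consumed by deprotonation at C5 or attack the ketone. The fallback sets out from 20 and puts C1 under reagent control:
- chloromethyllithium (from ICH2Cl and MeLi, −78 °C) adds to the aldehyde to give the chlorohydrin mixture F2;
- Dess–Martin oxidation gives the chloromethyl ketone F3;
- Corey–Bakshi–Shibata (CBS) reduction with BH3·SMe2, using the oxazaborolidine enantiomer that delivers the (1R)-alcohol, gives the (1R)-chlorohydrin F4. It should reduce the activated, unhindered chloromethyl ketone in preference to the C6 ketone;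
- DBU in CH2Cl2 closes F4 to 21 with retention at C1.

**Step 10.** Reduction of the hindered nitronate may stop at the oxime or involve the aldehyde. During equilibration the C7 enolate may expel O8, or the C4=C3 alkene may move into conjugation. The fallback sets out from 15 and avoids the nitronate: SnCl2, PhSH and Et3N reduce the secondary nitro group to the oxime F5, and transoximation with aqueous glyoxylic acid releases 17, which is then equilibrated as in the route.

**Step 7.** The nitronate may add in conjugate fashion to the β-unsubstituted enal, or the enal may polymerise under base. The fallback sets out from 9 and masks the alkene: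
- benzeneselenol adds to 9 to give the β-seleno aldehyde F6;
- Henry addition of 10 gives the nitro aldol F7;
- MsCl and Et3N dehydrate it to the nitroalkene F8;
- oxidation with H2O2 at 0 °C and selenoxide syn-elimination restore the 1,1-disubstituted alkene and give 13.

**Step 2.** Olefination of the hemiketal may be sluggish, and long exposure to the basic ylide may epimerise C9 next to the transient ketone. The fallback sets out from 2: silylation (t-BuMe2SiCl, imidazole, DMF) traps the open-chain form as the keto silyl ether F9. This free ketone undergoes the same Wittig reaction faster and at lower temperature to give the enol ether F10, and Bu4NF removes the silyl group to return to 3.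

## Further compounds

F1 | step 9 | trimethylsilyl enol ether of 6 | COC(=O)/C=C/[C@H]1OC(C)(C)O[C@H]1C(C)=CO[Si](C)(C)C
F2 | step 13 | chlorohydrin from 20 (C1 epimers) | O=C1O[C@@H]2[C@@H](C1)C(=O)[C@@H](C(=C)CO[Si](c3ccccc3)(c3ccccc3)C(C)(C)C)[C@](C)(C(O)CCl)[C@@H]2O[Si](CC)(CC)CC
F3 | step 13 | chloromethyl ketone on C10 | O=C1O[C@@H]2[C@@H](C1)C(=O)[C@@H](C(=C)CO[Si](c3ccccc3)(c3ccccc3)C(C)(C)C)[C@](C)(C(=O)CCl)[C@@H]2O[Si](CC)(CC)CC
F4 | step 13 | (1R)-chlorohydrin | O=C1O[C@@H]2[C@@H](C1)C(=O)[C@@H](C(=C)CO[Si](c3ccccc3)(c3ccccc3)C(C)(C)C)[C@](C)([C@@H](O)CCl)[C@@H]2O[Si](CC)(CC)CC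
F5 | step 10 | C6 oxime of the cyclohexane carbaldehyde | CC1(C)O[C@@H]2[C@@H](CC(=O)OC)C(=NO)[C@@H](C(=C)CO[Si](c3ccccc3)(c3ccccc3)C(C)(C)C)[C@](C)(C=O)[C@@H]2O1
F6 | step 7 | 3-(phenylselanyl)-2-[(tert-butyldiphenylsilyloxy)methyl]propanal | O=CC(C[Se]c1ccccc1)CO[Si](c1ccccc1)(c1ccccc1)C(C)(C)C
F7 | step 7 | nitro aldol of F6 | [O-][N+](=O)CC(O)C(C[Se]c1ccccc1)CO[Si](c1ccccc1)(c1ccccc1)C(C)(C)C
F8 | step 7 | (E)-nitroalkene with β-seleno side chain | [O-][N+](=O)/C=C/C(C[Se]c1ccccc1)CO[Si](c1ccccc1)(c1ccccc1)C(C)(C)C
F9 | step 2 | open-chain methyl ketone, primary tert-butyldimethylsilyl ether | CC(C)(C)[Si](C)(C)OC[C@H]1OC(C)(C)O[C@H]1C(C)=O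
F10 | step 2 | tert-butyldimethylsilyl ether of 3 | CC(C)(C)[Si](C)(C)OC[C@H]1OC(C)(C)O[C@H]1C(C)=COC
A1 | alternative 1 | cis-anti-cis tricyclic photoadduct (ester on C4, methyl on C10, C9 silyl ether) | O=C1[C@@H]2[C@@]3(C(=O)OC)CC[C@H]3[C@]2(C)[C@@H](O[Si](C)(C)C(C)(C)C)CC1
A2 | alternative 1 | 4-(tert-butyldimethylsilyloxy)-3-methylcyclohex-2-en-1-one | O=C1C=C(C)[C@@H](O[Si](C)(C)C(C)(C)C)CC1
A3 | alternative 1 | methyl cyclobut-1-enecarboxylate | COC(=O)C1=CCC1
A4 | alternative 2 | protected elemanolide core with α-methylene lactone (C6 PMB ether, C9 TES ether, C15 TBDPS ether, C10 vinyl) | C=C1C(=O)O[C@@H]2[C@@H]1[C@@H](OCc3ccc(OC)cc3)[C@@H](C(=C)CO[Si](c3ccccc3)(c3ccccc3)C(C)(C)C)[C@](C)(C=C)[C@@H]2O[Si](CC)(CC)CC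
A5 | alternative 3 | 2-(1-phenylethoxy)-4-methyl-8-isopropylidenebicyclo[3.2.1]oct-6-en-3-one (1-phenylethoxy group of the hand that gives this bicycle; the structure does not show that hand) | CC(c1ccccc1)O[C@@H]2[C@H]1C=C[C@H](C1=C(C)C)[C@@H](C)C2=O
A6 | alternative 3 | 6,6-dimethylfulvene | CC(C)=C1C=CC=C1
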